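**Plan**
1. The target is a terphenyl of three phloroglucinol rings. Central ring B (atoms B1–B6) carries ring A on B1 and ring C on B5, OH on B2, B4 and B6, and H on B3. Each outer ring bears one ortho O-sulfate.
2. The retrosynthesis first cuts the two S–O bonds, then three bonds of ring B: B2–B3, B4–B5 and B6–B1.
3. This works because oxygenated B2, B4, B6 alternate with aryl-, H- and aryl-bearing B1, B3, B5. That is the pattern of a head-to-tail trimer of three ynol ethers: B1≡B2 and B5≡B6 from two aryl siloxyalkynes, B3≡B4 from siloxyacetylene.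
4. Forward, rings A and C come ready-made from 2,4,6-trihydroxybenzaldehyde (two benzyl ethers, one MOM ether on the future sulfate oxygen, CHO converted into C≡C–OSi). Ring B is the only ring built, by a rhodium-catalysed [2+2+2] cyclotrimerisation, so neither crowded biaryl bond is made by coupling.
5. The silyl ethers are then exchanged for benzyl ethers, the MOM ethers removed, the two freed phenols sulfated and all benzyl groups hydrogenolysed.
6. Stereochemistry: there is no stereocentre and the biaryl axes carry no descriptor, so nothing has to be set.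

Key step: step 6

Remark on the chemistry: the target is drawn as the free bis(hydrogen sulfate); it is made as its disodium salt and protonated in the last operation.
Remark on the chemistry: the two biaryl axes have no descriptor in the target and are treated as stereochemically undefined.

**Route**

Step 1
Reactants: 1 2,4,6-trihydroxybenzaldehyde; 2 benzyl bromide
Product: 3 2,4-bis(benzyloxy)-6-hydroxybenzaldehyde
Conditions: BnBr (2.1 equiv), K2CO3, DMF, 0 °C to rt
Reagents that add atoms: benzyl bromide, BrCc1ccccc1
Why: Williamson etherification in which the 4-OH and one 2-OH are alkylated, while the last ortho-OH is held in a hydrogen bond to the formyl oxygen and should stay free, a selectivity well established for 2,4,6-trihydroxyaryl carbonyl compounds.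

Step 2
Reactants: 3 2,4-bis(benzyloxy)-6-hydroxybenzaldehyde; 4 chloromethyl methyl ether
Product: 5 2,4-bis(benzyloxy)-6-(methoxymethoxy)benzaldehyde
Conditions: MOMCl (1.5 equiv), K2CO3, acetone, 50 °C
Reagents that add atoms: chloromethyl methyl ether, COCCl
Why: The chelated phenol is O-alkylated by the highly reactive α-chloro ether under carbonate (Williamson-type acetal formation), which marks this oxygen as the later sulfate site with a group orthogonal to benzyl and silyl ethers.

Step 3
Reactants: 5 2,4-bis(benzyloxy)-6-(methoxymethoxy)benzaldehyde; 6 dimethyl (1-diazo-2-oxopropyl)phosphonate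
Product: 7 1,5-bis(benzyloxy)-2-ethynyl-3-(methoxymethoxy)benzene
Conditions: Ohira–Bestmann reagent (1.5 equiv), K2CO3, MeOH–THF, rt
Reagents that add atoms: dimethyl (1-diazo-2-oxopropyl)phosphonate, COP(=O)(OC)C(=[N+]=[N-])C(C)=O
Why: Seyferth–Gilbert homologation in its Ohira–Bestmann form, in which the diazomethylphosphonate anion formed in situ olefinates the aldehyde and the diazoalkene loses N2 with a 1,2-hydride shift to the terminal alkyne, under mild carbonate conditions that leave MOM and benzyl ethers untouched.

Step 4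
Reactants: 7 1,5-bis(benzyloxy)-2-ethynyl-3-(methoxymethoxy)benzene; 8 tert-butyl hydroperoxide; 9 triisopropylsilyl trifluoromethanesulfonate
Product: 12 ({[2,4-bis(benzyloxy)-6-(methoxymethoxy)phenyl]ethynyl}oxy)triisopropylsilane, via lithium acetylide 10 (not isolated), via lithium arylethynolate 11 (not isolated)
Conditions: LiN(SiMe3)2, THF, −78 °C; LiOOt-Bu (from t-BuOOH and LiN(SiMe3)2), −78 to 0 °C; i-Pr3SiOTf, −78 to 0 °C
Reagents that add atoms: tert-butyl hydroperoxide, CC(C)(C)OO; triisopropylsilyl trifluoromethanesulfonate, CC(C)[Si](OS(=O)(=O)C(F)(F)F)(C(C)C)C(C)C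
Why: The acetylide carbon attacks the peroxide oxygen of lithium tert-butyl peroxide (electrophilic oxygenation of an acetylide to an ynolate) and the bulky, hard silyl triflate traps the ynolate on oxygen, the standard passage from terminal alkynes to 1-siloxyalkynes, which here avoids nucleophilic addition to a di-ortho-substituted benzoate.

Step 5
Reactants: 13 3-phenylisoxazole; 9 triisopropylsilyl trifluoromethanesulfonate
Product: 16 (ethynyloxy)triisopropylsilane, via 5-lithio-3-phenylisoxazole 14 (not isolated), via lithium ethynolate 15 (not isolated)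
Conditions: n-BuLi (1.0 equiv), THF, −78 to −50 °C; i-Pr3SiOTf, −78 to 0 °C; distillation
Reagents that add atoms: triisopropylsilyl trifluoromethanesulfonate, CC(C)[Si](OS(=O)(=O)C(F)(F)F)(C(C)C)C(C)C
Why: Lithiation of a 3-substituted isoxazole at C5 triggers the known cycloreversion into a nitrile and a lithium ynolate, and O-silylation with the hindered triflate as in step 4 should give the terminal siloxyalkyne, separable from benzonitrile by distillation.

Step 6
Reactants: 12 ({[2,4-bis(benzyloxy)-6-(methoxymethoxy)phenyl]ethynyl}oxy)triisopropylsilane (two molecules enter); 16 (ethynyloxy)triisopropylsilane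
Product: 17 2,4-bis[2,4-bis(benzyloxy)-6-(methoxymethoxy)phenyl]-1,3,5-tris(triisopropylsilyloxy)benzene
Conditions: [Rh(cod)2]BF4 (10 mol %), rac-H8-BINAP (10 mol %), activated with H2 then Ar, CH2Cl2, rt; 16 added by syringe pump to 12 (2.5 equiv)
Reagents that add atoms: none
Why: Proposed new method: monovalent rhodium should couple 16 and one molecule of 12 oxidatively to a rhodacyclopentadiene of trivalent rhodium, the electron-poor oxygen-bearing carbon of one ynol ether bonding to the nucleophilic remote carbon of the other; a second molecule of 12 then inserts in the same head-to-tail sense and reductive elimination closes ring B, a six-membered carbocycle formed by an intermolecular [2+2+2] cycloaddition that makes B2–B3, B4–B5 and B6–B1 at once. The closest known reaction type is the cyclotrimerisation and cross-trimerisation of terminal alkynes, alkynyl ethers and ynamides with cationic rhodium–bisphosphine catalysts, in which heteroatom-polarised alkynes couple head to tail; a mixed trimer of two hindered internal siloxyalkynes and one terminal siloxyalkyne is without precedent. No stereocentre is created, and the two crowded biaryl bonds are not formed here but arrive as the aryl–alkyne bonds of 12. The step needs chemoselectivity for the two-to-one trimer, which is sought by feeding 16 slowly into an excess of 12, since three molecules of 12 are too crowded to combine and dilute 16 should homotrimerise slowly. It also needs head-to-tail regioselectivity, which rests on the uniform polarisation of the three C≡C–O units.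

Step 7
Reactants: 17 2,4-bis[2,4-bis(benzyloxy)-6-(methoxymethoxy)phenyl]-1,3,5-tris(triisopropylsilyloxy)benzene; 2 benzyl bromide
Product: 18 1,3,5-tris(benzyloxy)-2,4-bis[2,4-bis(benzyloxy)-6-(methoxymethoxy)phenyl]benzene
Conditions: CsF, BnBr (excess), DMF, rt to 50 °C
Reagents that add atoms: benzyl bromide, BrCc1ccccc1
Why: Fluoride cleaves each aryl silyl ether and the caesium phenoxide is benzylated as it forms (one-pot desilylation–Williamson etherification), so the oxidation-prone free triol should never accumulate and O-alkylation is favoured over C-benzylation at B3 in DMF.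

Step 8
Reactants: 18 1,3,5-tris(benzyloxy)-2,4-bis[2,4-bis(benzyloxy)-6-(methoxymethoxy)phenyl]benzene
Product: 19 2,2'-[2,4,6-tris(benzyloxy)-1,3-phenylene]bis[3,5-bis(benzyloxy)phenol]
Conditions: aq. HCl (3 equiv), MeOH–THF, 50 °C
Reagents that add atoms: none
Why: Acid-catalysed acetal exchange (MOM cleavage) with methanol as acceptor should free only the two phenols next to the biaryl bonds, since benzyl ethers are stable to dilute HCl.

Step 9
Reactants: 19 2,2'-[2,4,6-tris(benzyloxy)-1,3-phenylene]bis[3,5-bis(benzyloxy)phenol]; 20 sulfur trioxide–pyridine complex; 21 sodium hydroxide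
Product: 23 disodium 2,2'-[2,4,6-tris(benzyloxy)-1,3-phenylene]bis[3,5-bis(benzyloxy)phenyl] bis(sulfate), via bis(pyridinium) sulfate 22 (not isolated)
Conditions: SO3·pyridine (8 equiv), pyridine, 40 °C; aq. NaOH to pH 9
Reagents that add atoms: sulfur trioxide–pyridine complex, [O-]S(=O)(=O)[n+]1ccccc1; sodium hydroxide, [Na+].[OH-]
Why: O-sulfation of phenols with the sulfur trioxide–pyridine complex can take place only at the two free hydroxyl groups, every other oxygen being a benzyl ether, and basification should give the stable disodium salt.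

Step 10
Reactants: 23 disodium 2,2'-[2,4,6-tris(benzyloxy)-1,3-phenylene]bis[3,5-bis(benzyloxy)phenyl] bis(sulfate)
Product: 25 2,2'-(2,4,6-trihydroxy-1,3-phenylene)bis(3,5-dihydroxyphenyl) bis(hydrogen sulfate) (CNP0320583.0), via target disodium salt 24 (not isolated)
Conditions: H2 (1 atm), 10% Pd/C, MeOH–THF–H2O, rt; aq. HCl (2.0 equiv), 0 °C, C18 desalting, lyophilisation
Reagents that add atoms: none
Why: Catalytic hydrogenolysis should cleave all seven benzyl ethers while aryl sulfate salts are inert to H2 over Pd/C, and brief protonation with two equivalents of acid in the cold gives the acid form drawn for the target.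

**Compound list**

1 | 2,4,6-trihydroxybenzaldehyde | O=Cc1c(O)cc(O)cc1O | starting material
2 | benzyl bromide | BrCc1ccccc1 | starting material
3 | 2,4-bis(benzyloxy)-6-hydroxybenzaldehyde | O=Cc1c(O)cc(OCc2ccccc2)cc1OCc1ccccc1 | intermediate
4 | chloromethyl methyl ether | COCCl | starting material
5 | 2,4-bis(benzyloxy)-6-(methoxymethoxy)benzaldehyde | COCOc1cc(OCc2ccccc2)cc(OCc2ccccc2)c1C=O | intermediate
6 | dimethyl (1-diazo-2-oxopropyl)phosphonate | COP(=O)(OC)C(=[N+]=[N-])C(C)=O | starting material
7 | 1,5-bis(benzyloxy)-2-ethynyl-3-(methoxymethoxy)benzene | COCOc1cc(OCc2ccccc2)cc(OCc2ccccc2)c1C#C | intermediate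
8 | tert-butyl hydroperoxide | CC(C)(C)OO | starting material
9 | triisopropylsilyl trifluoromethanesulfonate | CC(C)[Si](OS(=O)(=O)C(F)(F)F)(C(C)C)C(C)C | starting material
10 | lithium [2,4-bis(benzyloxy)-6-(methoxymethoxy)phenyl]acetylide | [Li]C#Cc1c(OCOC)cc(OCc2ccccc2)cc1OCc1ccccc1 | intermediate (not isolated)
11 | lithium 2-[2,4-bis(benzyloxy)-6-(methoxymethoxy)phenyl]ethynolate | [Li+].[O-]C#Cc1c(OCOC)cc(OCc2ccccc2)cc1OCc1ccccc1 | intermediate (not isolated)
12 | ({[2,4-bis(benzyloxy)-6-(methoxymethoxy)phenyl]ethynyl}oxy)triisopropylsilane | COCOc1cc(OCc2ccccc2)cc(OCc2ccccc2)c1C#CO[Si](C(C)C)(C(C)C)C(C)C | intermediate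
13 | 3-phenylisoxazole | c1ccc(-c2ccon2)cc1 | starting material
14 | 5-lithio-3-phenylisoxazole | [Li]c1cc(-c2ccccc2)no1 | intermediate (not isolated)
15 | lithium ethynolate | [Li+].[O-]C#C | intermediate (not isolated)
16 | (ethynyloxy)triisopropylsilane | C#CO[Si](C(C)C)(C(C)C)C(C)C | intermediate
17 | 2,4-bis[2,4-bis(benzyloxy)-6-(methoxymethoxy)phenyl]-1,3,5-tris(triisopropylsilyloxy)benzene | COCOc1cc(OCc2ccccc2)cc(OCc2ccccc2)c1-c1c(O[Si](C(C)C)(C(C)C)C(C)C)cc(O[Si](C(C)C)(C(C)C)C(C)C)c(-c2c(OCOC)cc(OCc3ccccc3)cc2OCc2ccccc2)c1O[Si](C(C)C)(C(C)C)C(C)C | intermediate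
18 | 1,3,5-tris(benzyloxy)-2,4-bis[2,4-bis(benzyloxy)-6-(methoxymethoxy)phenyl]benzene | COCOc1cc(OCc2ccccc2)cc(OCc2ccccc2)c1-c1c(OCc2ccccc2)cc(OCc2ccccc2)c(-c2c(OCOC)cc(OCc3ccccc3)cc2OCc2ccccc2)c1OCc1ccccc1 | intermediate
19 | 2,2'-[2,4,6-tris(benzyloxy)-1,3-phenylene]bis[3,5-bis(benzyloxy)phenol] | Oc1cc(OCc2ccccc2)cc(OCc2ccccc2)c1-c1c(OCc2ccccc2)cc(OCc2ccccc2)c(-c2c(O)cc(OCc3ccccc3)cc2OCc2ccccc2)c1OCc1ccccc1 | intermediate
20 | sulfur trioxide–pyridine complex | [O-]S(=O)(=O)[n+]1ccccc1 | starting material
21 | sodium hydroxide | [Na+].[OH-] | starting material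
22 | bis(pyridinium) 2,2'-[2,4,6-tris(benzyloxy)-1,3-phenylene]bis[3,5-bis(benzyloxy)phenyl] bis(sulfate) | c1cc[nH+]cc1.c1cc[nH+]cc1.[O-]S(=O)(=O)Oc1cc(OCc2ccccc2)cc(OCc2ccccc2)c1-c1c(OCc2ccccc2)cc(OCc2ccccc2)c(-c2c(OS(=O)(=O)[O-])cc(OCc3ccccc3)cc2OCc2ccccc2)c1OCc1ccccc1 | intermediate (not isolated)
23 | disodium 2,2'-[2,4,6-tris(benzyloxy)-1,3-phenylene]bis[3,5-bis(benzyloxy)phenyl] bis(sulfate) | [Na+].[Na+].[O-]S(=O)(=O)Oc1cc(OCc2ccccc2)cc(OCc2ccccc2)c1-c1c(OCc2ccccc2)cc(OCc2ccccc2)c(-c2c(OS(=O)(=O)[O-])cc(OCc3ccccc3)cc2OCc2ccccc2)c1OCc1ccccc1 | intermediate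
24 | disodium 2,2'-(2,4,6-trihydroxy-1,3-phenylene)bis(3,5-dihydroxyphenyl) bis(sulfate) | [Na+].[Na+].[O-]S(=O)(=O)Oc1cc(O)cc(O)c1-c1c(O)cc(O)c(-c2c(O)cc(O)cc2OS(=O)(=O)[O-])c1O | intermediate (not isolated)
25 | 2,2'-(2,4,6-trihydroxy-1,3-phenylene)bis(3,5-dihydroxyphenyl) bis(hydrogen sulfate) (CNP0320583.0) | O=S(=O)(O)Oc1cc(O)cc(O)c1-c1c(O)cc(O)c(-c2c(O)cc(O)cc2OS(=O)(=O)O)c1O | target

**Count and risks**

Total step count: 10. Longest linear sequence: 9 steps (steps 1, 2, 3, 4, 6, 7, 8, 9, 10); step 5 is a one-step side branch.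

Steps most likely to fail:

1. Step 6 (proposed new method). The terminal ynol ether may homotrimerise faster than it cross-trimerises, the hindered internal alkyne may fail to enter the rhodacycle, or insertion may occur head to head. The fallback uses known cross-coupling, sets out from benzyl bromide 2 and chloromethyl methyl ether 4, and returns to the route at 18. Commercial phloroglucinol would be O-benzylated with 2 (K2CO3, DMF) to 1,3,5-tris(benzyloxy)benzene F1. N-Bromosuccinimide (2 equiv, CH2Cl2, 0 °C) would then give 2,4-dibromo-1,3,5-tris(benzyloxy)benzene F2. Commercial 3,5-bis(benzyloxy)phenol would be protected with 4 (K2CO3, acetone) as 1,3-bis(benzyloxy)-5-(methoxymethoxy)benzene F3. Directed ortho-metalation between the MOM ether and a benzyl ether (n-BuLi, THF, 0 °C), then B(OMe)3 and aqueous NH4Cl, would give [2,4-bis(benzyloxy)-6-(methoxymethoxy)phenyl]boronic acid F4. A twofold Suzuki–Miyaura coupling of F2 with F4 (Pd(OAc)2, SPhos, K3PO4, toluene–water, 100 °C), a reaction type established for tetra-ortho-substituted biaryls, would deliver 18 directly.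

2. Step 5. The parent ynolate may be silylated on carbon (ketene formation) instead of oxygen, or the volatile siloxyalkyne may be lost on isolation. The fallback replaces 16 by a terminal ynol ether whose C–O bond exists before the alkyne is formed; it sets out from 12 and returns at 18. Benzyl alcohol, KH and trichloroethylene (THF, rt) would give benzyl (E)-1,2-dichlorovinyl ether F5. n-BuLi (2.2 equiv, −78 °C) followed by a methanol quench would give benzyl ethynyl ether F6. F6 would replace 16 under the conditions of step 6, kept at or below rt because of its thermal lability. This would give 5-(benzyloxy)-2,4-bis[2,4-bis(benzyloxy)-6-(methoxymethoxy)phenyl]-1,3-bis(triisopropylsilyloxy)benzene F7, in which the B4 oxygen is already benzylated. The conditions of step 7 would then convert F7 into 18.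

3. Step 4. Oxygen transfer to the hindered, electron-rich acetylide may stay incomplete, or the acid-sensitive aryl siloxyalkyne may hydrolyse during isolation. The fallback reaches the ynolate by rearrangement instead of oxidation; it sets out from 5 and returns at 11. Pinnick oxidation (NaClO2, NaH2PO4, 2-methyl-2-butene, t-BuOH–H2O) would give 2,4-bis(benzyloxy)-6-(methoxymethoxy)benzoic acid F8. MeI and K2CO3 in DMF would give methyl 2,4-bis(benzyloxy)-6-(methoxymethoxy)benzoate F9. Kowalski homologation would follow: LiCHBr2 from CH2Br2 and lithium 2,2,6,6-tetramethylpiperidide (THF, −78 °C), then LiN(SiMe3)2, then n-BuLi (−78 °C to rt). The 1,2-aryl shift of the carbenoid should give ynolate 11, which is silylated with 9 as in step 4 to give 12.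

**Further compounds**

F1 | step 6 | 1,3,5-tris(benzyloxy)benzene | c1ccc(COc2cc(OCc3ccccc3)cc(OCc3ccccc3)c2)cc1
F2 | step 6 | 2,4-dibromo-1,3,5-tris(benzyloxy)benzene | Brc1c(OCc2ccccc2)cc(OCc2ccccc2)c(Br)c1OCc1ccccc1
F3 | step 6 | 1,3-bis(benzyloxy)-5-(methoxymethoxy)benzene | COCOc1cc(OCc2ccccc2)cc(OCc2ccccc2)c1
F4 | step 6 | [2,4-bis(benzyloxy)-6-(methoxymethoxy)phenyl]boronic acid | COCOc1cc(OCc2ccccc2)cc(OCc2ccccc2)c1B(O)O
F5 | step 5 | benzyl (E)-1,2-dichlorovinyl ether | Cl/C=C(/Cl)OCc1ccccc1
F6 | step 5 | benzyl ethynyl ether | C#COCc1ccccc1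
F7 | step 5 | 5-(benzyloxy)-2,4-bis[2,4-bis(benzyloxy)-6-(methoxymethoxy)phenyl]-1,3-bis(triisopropylsilyloxy)benzene | COCOc1cc(OCc2ccccc2)cc(OCc2ccccc2)c1-c1c(O[Si](C(C)C)(C(C)C)C(C)C)cc(OCc2ccccc2)c(-c2c(OCOC)cc(OCc3ccccc3)cc2OCc2ccccc2)c1O[Si](C(C)C)(C(C)C)C(C)C
F8 | step 4 | 2,4-bis(benzyloxy)-6-(methoxymethoxy)benzoic acid | COCOc1cc(OCc2ccccc2)cc(OCc2ccccc2)c1C(=O)O
F9 | step 4 | methyl 2,4-bis(benzyloxy)-6-(methoxymethoxy)benzoate | COCOc1cc(OCc2ccccc2)cc(OCc2ccccc2)c1C(=O)OC
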